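**Retrosynthetic overview**

1. The three esters go on last: senecioate by acylation, the acetate together with the neighbouring carbinol by Evans–Tishchenko reduction of a β-hydroxy ketone, the angelate by mixed-anhydride acylation of the primary alcohol.
2. Tricyclic diol-dione 16 is cut back in one operation to monocyclic keto aldehyde 13: the CH2–CH(OH) bond of the seven-membered ring (Mukaiyama aldol) and the cyclobutane bond between the α′-carbon of the cyclohexenone and the methyl-bearing quaternary carbon (capture of a 2-silyloxyallyl cation).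
3. Enabling feature: the side-chain ketone carbon (later the senecioate carbinol) lies between the quaternary cyclobutane carbon and the ring CH2, 1,4 to the enone carbonyl and 1,3 to the acetate carbinol; one C–C(=O)–C unit can therefore be an enol nucleophile at CH2 (toward the neopentyl aldehyde) and an oxyallyl electrophile at its oxygenated tertiary carbon (toward the cross-conjugated dienol of the six-membered ring), and the cis-4,5 substitution of the cyclohexenone holds both chains on one face.
4. 13 arises by ozonolysis of the sacrificial ring A of cis-decalin 12, made by Diels–Alder reaction of cyclohexadienone 5 with silyloxydiene 7; the quaternary stereocentre of 5 comes from an organocatalytic Michael/aldol (Robinson) sequence.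
5. Ring order: sacrificial cyclohexenone A (Robinson) → cyclohexenone B of the target (Diels–Alder) → temporary lactone bridge → cleavage of ring A → seven-membered ring, then cyclobutane (key step).

Key step: step 10

Assumption: ethyl 2-methyl-3-oxopropanoate is taken as a commercial compound, and the quinidine-derived catalyst of step 1 is taken to give the R adduct; if the sense of induction is opposite, the quinine-derived pseudoenantiomer is used.

Step 1
Reactants: 1 ethyl 2-methyl-3-oxopropanoate; 2 pent-1-en-3-one
Product: 3 ethyl (R)-2-formyl-2-methyl-5-oxoheptanoate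
Conditions: 9-O-(9-phenanthryl)cupreidine (10 mol%), CH2Cl2, −24 °C
Reagents that add atoms: none
Why: Organocatalytic asymmetric Michael addition of an α-substituted 1,3-dicarbonyl donor to a vinyl ketone; the bifunctional cinchona catalyst binds the enolised formyl ester and directs the enone to one enantiotopic face, which sets the quaternary stereocentre.

Step 2
Reactants: 3 ethyl (R)-2-formyl-2-methyl-5-oxoheptanoate
Product: 4 ethyl (R)-1,3-dimethyl-4-oxocyclohex-2-ene-1-carboxylate
Conditions: p-TsOH·H2O (10 mol%), PhMe, reflux, Dean–Stark trap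
Reagents that add atoms: none
Why: Acid-catalysed intramolecular aldol condensation (ring closure of a Robinson annulation) of the ethyl ketone through its more substituted enol onto the non-enolisable aldehyde should give only the six-membered α-methyl enone and leaves the quaternary centre untouched.

Step 3
Reactants: 4 ethyl (R)-1,3-dimethyl-4-oxocyclohex-2-ene-1-carboxylate
Product: 5 ethyl (R)-1,3-dimethyl-4-oxocyclohexa-2,5-diene-1-carboxylate
Conditions: IBX (2 equiv), DMSO, 75 °C
Reagents that add atoms: none
Why: IBX dehydrogenation through the only enolisable α-CH2 should give the cross-conjugated dienone, whose aromatisation is blocked by the quaternary carbon.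

Step 4
Reactants: 6 (E)-pent-3-en-2-one
Product: 7 (E)-2-(tert-butyldimethylsilyloxy)penta-1,3-diene
Conditions: TBSOTf, Et3N, Et2O, 0 °C
Reagents that add atoms: tert-butyldimethylsilyl triflate, CC(C)(C)[Si](C)(C)OS(=O)(=O)C(F)(F)F
Why: Soft enolisation of the methyl ketone (silyl enol ether formation) should give the 2-silyloxy diene with the E alkene retained.

Step 5
Reactants: 5 ethyl (R)-1,3-dimethyl-4-oxocyclohexa-2,5-diene-1-carboxylate; 7 (E)-2-(tert-butyldimethylsilyloxy)penta-1,3-diene
Product: 8 ethyl (1R,4aS,5S,8aR)-7-(tert-butyldimethylsilyloxy)-1,3,5-trimethyl-4-oxo-1,4,4a,5,8,8a-hexahydronaphthalene-1-carboxylate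
Conditions: PhMe, BHT (cat.), 120 °C, sealed tube
Reagents that add atoms: none
Why: Normal-demand Diels–Alder reaction at the unsubstituted enone double bond of 5 (the α-methyl enone is the poorer dienophile); the 2-silyloxy and 4-methyl groups of the diene both send its CH2 terminus to the β-carbon, the endo transition state gives the cis ring fusion, and addition to the face anti to the quaternary methyl group (syn to the smaller, planar ester) should set both ring-fusion centres relative to the quaternary carbon.

Step 6
Reactants: 8 ethyl (1R,4aS,5S,8aR)-7-(tert-butyldimethylsilyloxy)-1,3,5-trimethyl-4-oxo-1,4,4a,5,8,8a-hexahydronaphthalene-1-carboxylate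
Product: 10 7-(tert-butyldimethylsilyloxy)-1-(hydroxymethyl)-1,3,4,5-tetramethyl-1,4,4a,5,8,8a-hexahydronaphthalen-4-ol (cis-fused; CH2OH/4-OH/bonds into ring B on one face), via bridged lactone 9 (not isolated)
Conditions: MeLi, CeCl3, THF, −78 → 0 °C; then LiAlH4, 0 °C; Rochelle-salt work-up
Reagents that add atoms: methyllithium, [Li]C
Why: Organocerium 1,2-addition to the enone carbonyl from the convex face (anti to ring B) gives a tertiary alkoxide that should lactonise onto the cis ester, and LiAlH4 then reduces the lactone to the diol; the configuration of the new tertiary carbinol does not matter because this carbon is ionised in step 10.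

Step 7
Reactants: 10 diol (see step 6)
Product: 11 bis-silyl ether of 10 (primary OTBS; tertiary OTMS; ring B still the TBS enol ether)
Conditions: TBSCl (1.05 equiv), imidazole, DMF, 0 °C; then TMSCl, 23 °C
Reagents that add atoms: tert-butyldimethylsilyl chloride, CC(C)(C)[Si](C)(C)Cl; trimethylsilyl chloride, C[Si](C)(C)Cl
Why: Sequential silyl ether formation: the primary alcohol takes the bulky TBS group first, the hindered tertiary allylic alcohol is then capped as the TMS ether that later serves as the leaving group and prevents lactol formation after step 9.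

Step 8
Reactants: 11 bis-silyl ether (see step 7)
Product: 12 8-[(tert-butyldimethylsilyloxy)methyl]-4,5,6,8-tetramethyl-5-(trimethylsilyloxy)-4a,5,8,8a-tetrahydronaphthalen-2(1H)-one (cis-fused; stereocentres as in 11)
Conditions: Pd(OAc)2 (1.1 equiv), MeCN, 23 °C
Reagents that add atoms: none
Why: Saegusa–Ito oxidation of the regiodefined TBS enol ether; β-hydride elimination is only possible toward the methyl-bearing carbon, which gives the 3-methylcyclohexenone and erases the temporary methyl stereocentre.

Step 9
Reactants: 12 enone (see step 8)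
Product: 13 3-(tert-butyldimethylsilyloxy)-2-methyl-2-{3-methyl-5-oxo-2-[3-oxo-2-(trimethylsilyloxy)butan-2-yl]cyclohex-3-en-1-yl}propanal (ring substituents cis)
Conditions: O3, pyridine, CH2Cl2, −78 °C (dye end point); then Me2S, −78 → 23 °C
Reagents that add atoms: ozone, O=[O+][O-]
Why: Ozonolysis with reductive work-up should cleave the electron-rich trisubstituted alkene of ring A in preference to the electron-poor enone, unveiling the methyl ketone and the neopentyl aldehyde cis on the cyclohexenone.

Step 10
Reactants: 13 keto aldehyde (see step 9)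
Product: 16 5-hydroxy-6-(hydroxymethyl)-2,6,11-trimethyltricyclo[5.4.0.0(2,8)]undec-10-ene-3,9-dione (stereocentres as in 19), via bicyclic aldol enol silane 14 (not isolated), via persilylated tricycle 15 (not isolated)
Conditions: TMSOTf (5 equiv), Et3N (4 equiv), CH2Cl2, −78 → −20 °C, then 23 °C; then HF·pyridine, THF, 0 °C
Reagents that add atoms: none
Why: Proposed new method: TMSOTf/Et3N should turn the methyl ketone into its terminal enol silane and the enone into its cross-conjugated 2-silyloxydiene; the enol silane adds to the silyl-activated aldehyde (intramolecular Mukaiyama aldol, 7-(enolendo)-exo-trig), the β-silyloxy ketone is re-enolised toward the new CH to give 14, and on warming TMSOTf ionises the tertiary allylic OTMS group to a 2-silyloxyallyl cation embedded in the seven-membered ring, whose tertiary terminus is captured by the α′-carbon of the dienol silane (4-(enolexo)-exo-trig, cyclobutane) with loss of the silyl cation to restore the enone (15). The closest known chemistry is the one-pot enol-silane formation/Mukaiyama aldol under silyl triflate–amine conditions and the capture of unsymmetrical silyloxyallyl cations at their more substituted terminus by π-nucleophiles, joined here into a formal intramolecular (4+3) annulation that mirrors the bisabolyl-to-bergamotyl cation closure but is irreversible because the nucleophile is an enol silane. The carbinol centre is set in the aldol by a Felkin-type open transition state (attack anti to the CH2OTBS arm, silylated oxygen outside the forming ring). The cyclobutane methine and the quaternary methyl-bearing centre are fixed by the cis ring fusion, since the cationic carbon is already a member of the seven-membered ring and can bond only on the face that carries the six-membered ring, so the configuration of the silyl ether carbon in 13 is irrelevant. The step needs the aldol to precede ionisation (a tertiary silyl ether should ionise only on warming, the aldol runs cold) and capture at the tertiary, not the secondary, allyl terminus (more positive charge at the tertiary carbon, which sits axially over the diene).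

Step 11
Reactants: 16 diol-dione (see step 10)
Product: 17 [5-hydroxy-2,6,11-trimethyl-3,9-dioxotricyclo[5.4.0.0(2,8)]undec-10-en-6-yl]methyl (Z)-2-methylbut-2-enoate (stereocentres as in 19)
Conditions: angelic acid, 2,4,6-trichlorobenzoyl chloride, Et3N, PhMe, 23 °C; then 16, 50 °C
Reagents that add atoms: angelic acid, C/C=C(/C)C(=O)O
Why: Yamaguchi-type mixed-anhydride esterification without DMAP, a protocol that preserves the Z geometry of angelates, should acylate the primary alcohol and leave the hindered secondary β-hydroxy ketone alcohol free.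

Step 12
Reactants: 17 angelate (see step 11)
Product: 18 [5-acetoxy-3-hydroxy-2,6,11-trimethyl-9-oxotricyclo[5.4.0.0(2,8)]undec-10-en-6-yl]methyl (Z)-2-methylbut-2-enoate (stereocentres as in 19)
Conditions: CH3CHO (10 equiv), SmI2 (0.3 equiv, premixed with the aldehyde), THF, −10 °C
Reagents that add atoms: acetaldehyde, CC=O
Why: Evans–Tishchenko reduction: the samarium-bound hemiacetal formed from the hydroxyl and acetaldehyde delivers hydride intramolecularly to the β-ketone through a six-membered transition state, giving the 1,3-anti (trans) diol monoacetate, so the new carbinol centre and the acetate are set together while the enone, which has no β-hydroxyl, is untouched.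

Step 13
Reactants: 18 hydroxy acetate (see step 12)
Product: 19 target CNP0179010.1
Conditions: 3-methylbut-2-enoyl chloride, pyridine, DMAP (cat.), CH2Cl2, 0 → 23 °C
Reagents that add atoms: 3-methylbut-2-enoyl chloride, CC(C)=CC(=O)Cl
Why: DMAP-catalysed acylation of the remaining hindered secondary alcohol; the trans-1,3 acetate cannot migrate and the other esters are inert.

**Compound list**

1 | ethyl 2-methyl-3-oxopropanoate | CCOC(=O)C(C)C=O | starting material
2 | pent-1-en-3-one | CCC(=O)C=C | starting material
3 | ethyl (R)-2-formyl-2-methyl-5-oxoheptanoate | CCOC(=O)[C@](C=O)(C)CCC(=O)CC | intermediate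
4 | ethyl (R)-1,3-dimethyl-4-oxocyclohex-2-ene-1-carboxylate | CCOC(=O)[C@@]1(C)C=C(C)C(=O)CC1 | intermediate
5 | ethyl (R)-1,3-dimethyl-4-oxocyclohexa-2,5-diene-1-carboxylate | CCOC(=O)[C@@]1(C)C=C(C)C(=O)C=C1 | intermediate
6 | (E)-pent-3-en-2-one | C/C=C/C(C)=O | starting material
7 | (E)-2-(tert-butyldimethylsilyloxy)penta-1,3-diene | C=C(O[Si](C)(C)C(C)(C)C)/C=C/C | intermediate
8 | ethyl (1R,4aS,5S,8aR)-7-(tert-butyldimethylsilyloxy)-1,3,5-trimethyl-4-oxo-1,4,4a,5,8,8a-hexahydronaphthalene-1-carboxylate | CCOC(=O)[C@]1(C)[C@@H]2CC(O[Si](C)(C)C(C)(C)C)=C[C@H](C)[C@@H]2C(=O)C(C)=C1 | intermediate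
9 | bridged lactone (2-oxabicyclo[2.2.2]oct-5-en-3-one fused to the silyl enol ether ring; formed from the tertiary alkoxide and the cis ester) | O=C1O[C@]2(C)C(C)=C[C@@]1(C)[C@@H]3CC(O[Si](C)(C)C(C)(C)C)=C[C@H](C)[C@H]23 | intermediate
10 | 7-(tert-butyldimethylsilyloxy)-1-(hydroxymethyl)-1,3,4,5-tetramethyl-1,4,4a,5,8,8a-hexahydronaphthalen-4-ol | OC[C@]1(C)[C@@H]2CC(O[Si](C)(C)C(C)(C)C)=C[C@H](C)[C@@H]2[C@](C)(O)C(C)=C1 | intermediate
11 | bis-silyl ether of 10 (primary OTBS, tertiary OTMS) | CC(C)(C)[Si](C)(C)OC[C@]1(C)[C@@H]2CC(O[Si](C)(C)C(C)(C)C)=C[C@H](C)[C@@H]2[C@](C)(O[Si](C)(C)C)C(C)=C1 | intermediate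
12 | 8-[(tert-butyldimethylsilyloxy)methyl]-4,5,6,8-tetramethyl-5-(trimethylsilyloxy)-4a,5,8,8a-tetrahydronaphthalen-2(1H)-one | CC(C)(C)[Si](C)(C)OC[C@]1(C)[C@@H]2CC(=O)C=C(C)[C@@H]2[C@](C)(O[Si](C)(C)C)C(C)=C1 | intermediate
13 | 3-(tert-butyldimethylsilyloxy)-2-methyl-2-{3-methyl-5-oxo-2-[3-oxo-2-(trimethylsilyloxy)butan-2-yl]cyclohex-3-en-1-yl}propanal | CC(C)(C)[Si](C)(C)OC[C@](C=O)(C)[C@@H]1CC(=O)C=C(C)[C@@H]1[C@](C)(O[Si](C)(C)C)C(C)=O | intermediate
14 | bicyclic aldol enol silane (cis-fused silyloxycyclohexadiene/cycloheptene, tertiary allylic OTMS) | CC(C)(C)[Si](C)(C)OC[C@]1(C)[C@@H]2C=C(O[Si](C)(C)C)C=C(C)[C@@H]2[C@](C)(O[Si](C)(C)C)C(O[Si](C)(C)C)=C[C@H]1O[Si](C)(C)C | intermediate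
15 | persilylated tricycle (enol TMS ether of the bridge ketone, secondary OTMS, primary OTBS) | CC(C)(C)[Si](C)(C)OC[C@]1(C)[C@@H]2[C@H]3C(=O)C=C(C)[C@@H]2[C@@]3(C)C(O[Si](C)(C)C)=C[C@H]1O[Si](C)(C)C | intermediate
16 | 5-hydroxy-6-(hydroxymethyl)-2,6,11-trimethyltricyclo[5.4.0.0(2,8)]undec-10-ene-3,9-dione | OC[C@]1(C)[C@@H]2[C@H]3C(=O)C=C(C)[C@@H]2[C@@]3(C)C(=O)C[C@H]1O | intermediate
17 | [5-hydroxy-2,6,11-trimethyl-3,9-dioxotricyclo[5.4.0.0(2,8)]undec-10-en-6-yl]methyl (Z)-2-methylbut-2-enoate | C/C=C(/C)C(=O)OC[C@]1(C)[C@@H]2[C@H]3C(=O)C=C(C)[C@@H]2[C@@]3(C)C(=O)C[C@H]1O | intermediate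
18 | [5-acetoxy-3-hydroxy-2,6,11-trimethyl-9-oxotricyclo[5.4.0.0(2,8)]undec-10-en-6-yl]methyl (Z)-2-methylbut-2-enoate | C/C=C(/C)C(=O)OC[C@]1(C)[C@@H]2[C@H]3C(=O)C=C(C)[C@@H]2[C@@]3(C)[C@H](O)C[C@H]1OC(C)=O | intermediate
19 | CNP0179010.1 | C/C=C(/C)C(=O)OC[C@]1(C)[C@@H]2[C@H]3C(=O)C=C(C)[C@@H]2[C@@]3(C)[C@H](OC(=O)C=C(C)C)C[C@H]1OC(C)=O | target

**Step count and risks**

Total steps: 13. Longest linear sequence: 12 (steps 1–3 and 5–13; step 4 is a one-step side branch).

Steps most likely to fail:

1. Step 10 (proposed new method). The tertiary silyl ether may ionise before the aldol has closed the seven-membered ring; the free cation would then be captured at its unsubstituted CH2 terminus (six-membered ring) or lose a proton. After the aldol, the ring-bound cation may be captured at its secondary terminus (five-membered ring) instead of the tertiary one. Fallback, from 13 back to 16, with each bond made by a known reaction: the cascade is stopped after the aldol (TMSOTf/Et3N at −78 °C, cold NaHCO3 quench) to give the bicyclic aldol bis(trimethylsilyl) ether F1. Reductive cleavage of the α-silyloxy ketone with SmI2/HMPA gives the samarium enolate, which is trapped with TMSCl; the enone is converted in the same flask to its dienol silane with TMSOTf/Et3N, giving the bis(enol silane) F2, in which the nucleophilic side-chain carbon is fixed at the tertiary position. Oxidative cross-coupling of the two enol silanes with (NH4)2Ce(NO3)6/NaHCO3 in MeCN (known 1,4-diketone synthesis) then closes the cyclobutane, and HF·pyridine gives 16.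

2. Step 5. Facial selectivity may be poor or inverted (diene anti to the ester), which would give the wrong relation between the quaternary carbon and the ring fusion. Fallback, from 4 back to 9: the ester is exchanged for the much smaller nitrile, which should direct the diene to its own face more firmly. Aminolysis of 4 (Me3Al, NH4Cl) gives (R)-1,3-dimethyl-4-oxocyclohex-2-ene-1-carboxamide F3; dehydration (trifluoroacetic anhydride, pyridine) gives (R)-1,3-dimethyl-4-oxocyclohex-2-ene-1-carbonitrile F4; IBX gives (R)-1,3-dimethyl-4-oxocyclohexa-2,5-diene-1-carbonitrile F5; Diels–Alder reaction with 7 gives the cyano analogue of adduct 8 F6. MeLi/CeCl3 addition then gives an alkoxide that adds to the cis nitrile, and hydrolysis of the imidate on aqueous work-up gives lactone 9, which rejoins step 6 at the LiAlH4 stage.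

3. Step 9. Ozone may attack the enone double bond, or react sluggishly at the alkene flanked by two quaternary carbons; loss of the tertiary TMS ether would lead to a lactol. Fallback, from 12 back to 13: the electron-rich ring-A alkene is epoxidised with mCPBA/NaHCO3 (which does not touch the enone) to give the epoxide of 12 F7, and the epoxide is cleaved with buffered H5IO6 in aqueous THF to the same keto aldehyde 13.

**Further compounds**

F1 | step 10 | bicyclic aldol adduct of 13 (cis-fused cyclohexenone/cycloheptanone; tertiary and secondary OTMS, primary OTBS) | CC(C)(C)[Si](C)(C)OC[C@]1(C)[C@@H]2CC(=O)C=C(C)[C@@H]2[C@](C)(O[Si](C)(C)C)C(=O)C[C@H]1O[Si](C)(C)C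
F2 | step 10 | bis(enol silane): ring dienol TMS ether plus tetrasubstituted enol TMS ether in the seven-membered ring | CC(C)(C)[Si](C)(C)OC[C@]1(C)[C@@H]2C=C(O[Si](C)(C)C)C=C(C)[C@@H]2C(C)=C(O[Si](C)(C)C)C[C@H]1O[Si](C)(C)C
F3 | step 5 | (R)-1,3-dimethyl-4-oxocyclohex-2-ene-1-carboxamide | NC(=O)[C@@]1(C)C=C(C)C(=O)CC1
F4 | step 5 | (R)-1,3-dimethyl-4-oxocyclohex-2-ene-1-carbonitrile | N#C[C@@]1(C)C=C(C)C(=O)CC1
F5 | step 5 | (R)-1,3-dimethyl-4-oxocyclohexa-2,5-diene-1-carbonitrile | N#C[C@@]1(C)C=C(C)C(=O)C=C1
F6 | step 5 | cyano analogue of adduct 8 (7-(tert-butyldimethylsilyloxy)-1,3,5-trimethyl-4-oxo-1,4,4a,5,8,8a-hexahydronaphthalene-1-carbonitrile) | N#C[C@]1(C)[C@@H]2CC(O[Si](C)(C)C(C)(C)C)=C[C@H](C)[C@@H]2C(=O)C(C)=C1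
F7 | step 9 | epoxide of 12 at the ring-A alkene (oxygen on the face of the two methyl groups) | CC(C)(C)[Si](C)(C)OC[C@]1(C)[C@@H]2CC(=O)C=C(C)[C@@H]2[C@](C)(O[Si](C)(C)C)[C@@]3(C)O[C@H]31
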